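**Plan**

1. The target is achiral. Ring A (C1 OMe, C2 methyl, C3 OH, C4 acetyl, C5 OH, C6 bridge CH2) carries three meta oxygens of which only O1 is methylated, and this pattern is what lets a cyclobutenone/ynol ether benzannulation build the ring.
2. Retrosynthesis first cuts the prenyl C–C bond on ring B and the two acetyl C–C bonds, then the ring A bonds C2–C3, C4–C5 and C5–C6. This gives a 3-methoxy-2-methyl-4-(arylmethyl)cyclobutenone (C1, C2, C5, C6 and the bridge) and an alkoxyacetylene (C3, C4).
3. The cyclobutenone is cut into 1-methoxypropyne and the ketene of 3-[2,4,6-tris(benzyloxy)phenyl]propanoyl chloride, which comes from 2,4,6-trihydroxybenzaldehyde and Meldrum's acid. Ring B is bought, ring A is built.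
4. Forward order: ring B arm, four-membered ring, ring A by benzannulation, global ether cleavage, twofold C-acetylation, C-prenylation of the last free carbon of ring B.
5. O3 enters as a 1-adamantyl ether. Its ynol ether cannot fragment by retro-ene on heating, and BCl3 removes it together with the benzyl groups while the O1 methyl ether stays. A primary alkyl ether at O3 would end up as the second ether ortho to an already chelated acetyl and could not be cleaved selectively beside the O1 methyl ether.
6. No stereocentre has to be set: the sp3 centres of the cyclobutenone and of the cascade intermediates are racemic and disappear on aromatisation.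

Key step: step 7

Remark: 1-methoxypropyne and 1-(ethynyloxy)adamantane are treated as non-commercial and are made in steps 4 and 6; the double-bond geometries written for the transient ketenes are the expected ones (outward rotation of the arylmethyl group) and do not affect the product.

**Step 1**
Reactants: 1 2,4,6-trihydroxybenzaldehyde
Product: 2 2,4,6-tris(benzyloxy)benzaldehyde
Conditions: BnBr (3.6 equiv), K2CO3 (4.5 equiv), DMF, rt → 60 °C
Reagents that add atoms: benzyl bromide, BrCc1ccccc1
Why: Williamson ether synthesis; the formyl group lowers the C-nucleophilicity of the phloroglucinol nucleus, so carbonate in DMF should give O-benzylation at all three phenols, the two chelated ortho hydroxyls reacting last on warming.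

**Step 2**
Reactants: 2 2,4,6-tris(benzyloxy)benzaldehyde; 3 Meldrum's acid (2,2-dimethyl-1,3-dioxane-4,6-dione)
Product: 6 3-[2,4,6-tris(benzyloxy)phenyl]propanoic acid, via arylidene Meldrum's acid 4 (not isolated), via arylmethyl Meldrum's acid 5 (not isolated)
Conditions: HCO2H/Et3N (5:2), rt → 95 °C
Reagents that add atoms: none
Why: Knoevenagel condensation, conjugate transfer hydrogenation by formate and hydrolytic decarboxylation of the Meldrum's acid adduct should follow one another in one pot, and benzyl ethers are inert to formate in the absence of a hydrogenation catalyst.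

**Step 3**
Reactants: 6 3-[2,4,6-tris(benzyloxy)phenyl]propanoic acid
Product: 7 3-[2,4,6-tris(benzyloxy)phenyl]propanoyl chloride
Conditions: (COCl)2 (1.3 equiv), DMF (cat.), CH2Cl2, 0 °C → rt; concentrated, used crude at once
Reagents that add atoms: oxalyl chloride, ClC(=O)C(Cl)=O
Why: Acid chloride formation through the Vilsmeier-type chloroiminium reagent runs cold and without Lewis acid, and since both ortho positions of the arene are blocked no indanone can form.

**Step 4**
Reactants: 8 2-chloro-1,1-dimethoxyethane (chloroacetaldehyde dimethyl acetal)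
Product: 10 1-methoxyprop-1-yne, via sodium methoxyacetylide 9 (not isolated)
Conditions: NaNH2 (3.1 equiv), liquid NH3, −33 °C; then MeI (1.2 equiv), −33 °C; distillation
Reagents that add atoms: iodomethane, CI
Why: Twofold elimination (methanol, then HCl) by sodium amide gives the sodium alkoxyacetylide, which is C-methylated by SN2 reaction with MeI, the standard route to 1-alkoxy-1-alkynes.

**Step 5**
Reactants: 7 3-[2,4,6-tris(benzyloxy)phenyl]propanoyl chloride; 10 1-methoxyprop-1-yne
Product: 12 3-methoxy-2-methyl-4-{[2,4,6-tris(benzyloxy)phenyl]methyl}cyclobut-2-en-1-one (racemic), via monoalkylketene 11 (not isolated)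
Conditions: 10 (3 equiv), Et3N (1.5 equiv), CH2Cl2, 40 °C, slow addition of 7
Reagents that add atoms: none
Why: Dehydrochlorination gives the ketene, whose carbonyl carbon is attacked by the methyl-bearing carbon of the ynol ether in a regiospecific ketene–alkyne (2+2) cycloaddition, so that methoxy ends up at C3 and the arylmethyl group at C4 of the cyclobutenone; the new C4 centre is racemic and is erased in step 7.

**Step 6**
Reactants: 13 adamantan-1-ol
Product: 17 1-(ethynyloxy)adamantane, via dichlorovinyl ether 14 (not isolated), via chloroalkynyl ether 15 (not isolated), via lithium acetylide 16 (not isolated)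
Conditions: KH (1.2 equiv), THF, 0 °C → rt; Cl2C=CHCl (1.1 equiv), −50 °C → rt; n-BuLi (2.5 equiv), −78 → −40 °C; H2O, −78 °C
Reagents that add atoms: trichloroethylene, ClC=C(Cl)Cl
Why: Addition of the alkoxide to dichloroacetylene formed in situ from trichloroethylene gives the dichlorovinyl ether, which n-butyllithium converts by elimination and chlorine–lithium exchange into the lithium alkynyl ether, the general alcohol-to-alkoxyacetylene sequence applied here to a tertiary alcohol.

**Step 7**
Reactants: 12 3-methoxy-2-methyl-4-{[2,4,6-tris(benzyloxy)phenyl]methyl}cyclobut-2-en-1-one; 17 1-(ethynyloxy)adamantane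
Product: 22 5-(adamantan-1-yloxy)-3-methoxy-4-methyl-2-{[2,4,6-tris(benzyloxy)phenyl]methyl}phenol, via vinylketene 18 (not isolated), via alkenylcyclobutenone 19 (not isolated), via dienylketene 20 (not isolated), via cyclohexadienone 21 (not isolated)
Conditions: 17 (2.5 equiv), toluene, 80 → 110 °C, sealed tube, argon
Reagents that add atoms: none
Why: Heating opens 12 by conrotatory four-electron cleavage of the bond between the carbonyl carbon and the sp3 carbon, the arylmethyl group turning outward, to vinylketene 18; the unsubstituted, nucleophilic carbon of ynol ether 17 then bonds to the ketene carbonyl carbon and its oxygen-bearing carbon to the methyl-bearing ketene carbon in a (2+2) cycloaddition, which creates C4–C5 and C2–C3 of ring A in cyclobutenone 19. A second four-electron opening gives dienylketene 20, which closes ring A through a thermal disrotatory six-electron electrocyclisation (C5–C6) to cyclohexadienone 21, and enolisation gives phenol 22. The closest known reaction type is the Danheiser benzannulation of cyclobutenones with alkoxy- and silyloxyacetylenes, which has been extended to 3-oxygenated and 4-substituted cyclobutenones. No stereocentre is set: the racemic sp3 centres of 12, 19 and 21 all vanish, and only the isomer of 20 with the alkenyl group turned inward can cyclise, which reversible opening of 19 supplies. The selectivity the step needs is the orientation of the (2+2) addition, and the polarity of the partners (electrophilic ketene carbonyl carbon, nucleophilic β-carbon of the ynol ether) secures it, so that the adamantyloxy carbon lies next to the methyl-bearing carbon and C4 is left as the only hydrogen-bearing carbon of ring A. The 1-adamantyl ynol ether is used because it cannot shed an alkene by retro-ene fragmentation at these temperatures, as tert-butyl and secondary alkyl ynol ethers do.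

**Step 8**
Reactants: 22 5-(adamantan-1-yloxy)-3-methoxy-4-methyl-2-{[2,4,6-tris(benzyloxy)phenyl]methyl}phenol
Product: 23 2-[(4,6-dihydroxy-2-methoxy-3-methylphenyl)methyl]benzene-1,3,5-triol
Conditions: BCl3 (8 equiv), C6HMe5 (10 equiv), CH2Cl2, −78 → 0 °C; aqueous work-up under argon
Reagents that add atoms: none
Why: Lewis-acid ether cleavage; BCl3 ionises benzyl and tertiary alkyl aryl ethers at low temperature, pentamethylbenzene captures the benzyl cations so that the electron-rich rings are not C-benzylated, and the aryl methyl ether, which needs far more forcing conditions, should survive.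

**Step 9**
Reactants: 23 2-[(4,6-dihydroxy-2-methoxy-3-methylphenyl)methyl]benzene-1,3,5-triol
Product: 24 1-{3-[(3-acetyl-2,4,6-trihydroxyphenyl)methyl]-2,6-dihydroxy-4-methoxy-5-methylphenyl}ethan-1-one
Conditions: Ac2O (2.1 equiv), BF3·OEt2 (6 equiv), 1,4-dioxane, 0 °C → rt; then aq. NaOAc, 50 °C
Reagents that add atoms: acetic anhydride, CC(=O)OC(C)=O
Why: Friedel–Crafts C-acylation of phloroglucinol-type nuclei; ring A offers a single free carbon between two hydroxyls, ring B two equivalent ones, and the first acetyl group on ring B deactivates it enough for the stoichiometry to hold at one acetyl per ring.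

**Step 10**
Reactants: 24 1-{3-[(3-acetyl-2,4,6-trihydroxyphenyl)methyl]-2,6-dihydroxy-4-methoxy-5-methylphenyl}ethan-1-one
Product: 25 mallotojaponin, 1-{3-[(3-acetyl-2,4,6-trihydroxy-5-(3-methylbut-2-en-1-yl)phenyl)methyl]-2,6-dihydroxy-4-methoxy-5-methylphenyl}ethan-1-one
Conditions: prenyl bromide (1.1 equiv), 10% aq. KOH, 0 °C, argon; then 1 M HCl
Reagents that add atoms: 1-bromo-3-methylbut-2-ene (prenyl bromide), CC(C)=CCBr
Why: C-alkylation of an acylphloroglucinol phenoxide (a vinylogous enolate) in water, where hydrogen bonding to oxygen favours attack through carbon; the free carbon of ring B is the only unsubstituted nucleophilic carbon in the molecule, so rearomatising C-prenylation should occur there.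

**Compound list**

1 | 2,4,6-trihydroxybenzaldehyde | O=Cc1c(O)cc(O)cc1O | starting material
2 | 2,4,6-tris(benzyloxy)benzaldehyde | O=Cc1c(OCc2ccccc2)cc(OCc2ccccc2)cc1OCc1ccccc1 | intermediate
3 | Meldrum's acid (2,2-dimethyl-1,3-dioxane-4,6-dione) | CC1(C)OC(=O)CC(=O)O1 | starting material
4 | 2,2-dimethyl-5-{[2,4,6-tris(benzyloxy)phenyl]methylidene}-1,3-dioxane-4,6-dione | CC1(C)OC(=O)C(=Cc2c(OCc3ccccc3)cc(OCc3ccccc3)cc2OCc2ccccc2)C(=O)O1 | intermediate (not isolated)
5 | 2,2-dimethyl-5-{[2,4,6-tris(benzyloxy)phenyl]methyl}-1,3-dioxane-4,6-dione | CC1(C)OC(=O)C(Cc2c(OCc3ccccc3)cc(OCc3ccccc3)cc2OCc2ccccc2)C(=O)O1 | intermediate (not isolated)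
6 | 3-[2,4,6-tris(benzyloxy)phenyl]propanoic acid | OC(=O)CCc1c(OCc2ccccc2)cc(OCc2ccccc2)cc1OCc1ccccc1 | intermediate
7 | 3-[2,4,6-tris(benzyloxy)phenyl]propanoyl chloride | O=C(Cl)CCc1c(OCc2ccccc2)cc(OCc2ccccc2)cc1OCc1ccccc1 | intermediate
8 | 2-chloro-1,1-dimethoxyethane | COC(CCl)OC | starting material
9 | sodium 2-methoxyethynide | [Na]C#COC | intermediate (not isolated)
10 | 1-methoxyprop-1-yne | CC#COC | intermediate
11 | 3-[2,4,6-tris(benzyloxy)phenyl]prop-1-en-1-one (monoalkylketene) | O=C=CCc1c(OCc2ccccc2)cc(OCc2ccccc2)cc1OCc1ccccc1 | intermediate (not isolated)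
12 | 3-methoxy-2-methyl-4-{[2,4,6-tris(benzyloxy)phenyl]methyl}cyclobut-2-en-1-one (racemic) | COC1=C(C)C(=O)C1Cc1c(OCc2ccccc2)cc(OCc2ccccc2)cc1OCc1ccccc1 | intermediate
13 | adamantan-1-ol | OC12CC3CC(CC(C3)C1)C2 | starting material
14 | (E)-1-[(1,2-dichloroethenyl)oxy]adamantane | Cl/C=C(/Cl)OC12CC3CC(CC(C3)C1)C2 | intermediate (not isolated)
15 | 1-[(chloroethynyl)oxy]adamantane | ClC#COC12CC3CC(CC(C3)C1)C2 | intermediate (not isolated)
16 | lithium 2-(adamantan-1-yloxy)ethynide | [Li]C#COC12CC3CC(CC(C3)C1)C2 | intermediate (not isolated)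
17 | 1-(ethynyloxy)adamantane | C#COC12CC3CC(CC(C3)C1)C2 | intermediate
18 | (3Z)-3-methoxy-2-methyl-5-[2,4,6-tris(benzyloxy)phenyl]penta-1,3-dien-1-one (vinylketene) | O=C=C(C)/C(OC)=C/Cc1c(OCc2ccccc2)cc(OCc2ccccc2)cc1OCc1ccccc1 | intermediate (not isolated)
19 | 3-(adamantan-1-yloxy)-4-methyl-4-{(1Z)-1-methoxy-3-[2,4,6-tris(benzyloxy)phenyl]prop-1-en-1-yl}cyclobut-2-en-1-one (racemic) | O=C1C=C(OC23CC4CC(CC(C4)C2)C3)C1(C)/C(OC)=C/Cc1c(OCc2ccccc2)cc(OCc2ccccc2)cc1OCc1ccccc1 | intermediate (not isolated)
20 | (3E,5Z)-3-(adamantan-1-yloxy)-5-methoxy-4-methyl-7-[2,4,6-tris(benzyloxy)phenyl]hepta-1,3,5-trien-1-one (dienylketene) | O=C=C/C(OC12CC3CC(CC(C3)C1)C2)=C(C)\C(OC)=C\Cc1c(OCc2ccccc2)cc(OCc2ccccc2)cc1OCc1ccccc1 | intermediate (not isolated)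
21 | 3-(adamantan-1-yloxy)-5-methoxy-4-methyl-6-{[2,4,6-tris(benzyloxy)phenyl]methyl}cyclohexa-2,4-dien-1-one (racemic) | O=C1C=C(OC23CC4CC(CC(C4)C2)C3)C(C)=C(OC)C1Cc1c(OCc2ccccc2)cc(OCc2ccccc2)cc1OCc1ccccc1 | intermediate (not isolated)
22 | 5-(adamantan-1-yloxy)-3-methoxy-4-methyl-2-{[2,4,6-tris(benzyloxy)phenyl]methyl}phenol | COc1c(C)c(OC23CC4CC(CC(C4)C2)C3)cc(O)c1Cc1c(OCc2ccccc2)cc(OCc2ccccc2)cc1OCc1ccccc1 | intermediate
23 | 2-[(4,6-dihydroxy-2-methoxy-3-methylphenyl)methyl]benzene-1,3,5-triol | COc1c(C)c(O)cc(O)c1Cc1c(O)cc(O)cc1O | intermediate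
24 | 1-{3-[(3-acetyl-2,4,6-trihydroxyphenyl)methyl]-2,6-dihydroxy-4-methoxy-5-methylphenyl}ethan-1-one | COc1c(C)c(O)c(C(C)=O)c(O)c1Cc1c(O)cc(O)c(C(C)=O)c1O | intermediate
25 | mallotojaponin | COc1c(C)c(O)c(C(C)=O)c(O)c1Cc1c(O)c(CC=C(C)C)c(O)c(C(C)=O)c1O | target

**Step count and risks**

Total step count: 10.
Longest linear sequence: 8 steps (steps 1, 2, 3, 5, 7, 8, 9, 10, from 2,4,6-trihydroxybenzaldehyde).

Steps most likely to fail:

Step 7. The vinylogous-ester cyclobutenone may open more slowly than simple alkyl cyclobutenones. On prolonged heating the vinylketene could then be intercepted by the phenol already formed (ester formation) or dimerise instead of adding to the ynol ether. The fallback makes vinylketene 18 without the four-membered ring, by 1,4-dehydrochlorination, and sets out from 7. Acid chloride 7 should acylate the lithium enolate of methyl propanoate (LiN(iPr)2, THF, −78 °C) to give the β-keto ester methyl 2-methyl-3-oxo-5-[2,4,6-tris(benzyloxy)phenyl]pentanoate F1. Trimethyl orthoformate with catalytic TsOH in MeOH should turn it into the enol ether methyl 3-methoxy-2-methyl-5-[2,4,6-tris(benzyloxy)phenyl]pent-2-enoate F2. LiOH in THF/H2O should give 3-methoxy-2-methyl-5-[2,4,6-tris(benzyloxy)phenyl]pent-2-enoic acid F3, and (COCl)2 with catalytic DMF the chloride 3-methoxy-2-methyl-5-[2,4,6-tris(benzyloxy)phenyl]pent-2-enoyl chloride F4. Slow addition of F4 to Et3N and 17 in toluene at 80 °C should generate 18 by γ-deprotonation with loss of chloride; the unchanged cascade through 19, 20 and 21 then returns to the route at 22.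

Step 9. Ring B may take up a second acetyl group, one ring may stay unacylated, or acid may cleave or scramble the still unacylated diarylmethane bridge. The fallback is a Houben–Hoesch acylation and sets out from 23. MeCN, ZnCl2 and HCl gas in Et2O at 0 °C should give the twofold ketiminium salt 1,1'-bis(iminium) dichloride of 24 F5, which precipitates and is thereby shielded from further acylation. Hydrolysis in hot water returns to the route at 24.

Step 10. The ambident phenoxide may be O-prenylated, alkylated twice with dearomatisation at an already substituted carbon, or cyclised to a chroman on acidic work-up. The fallback replaces alkylation by halogenation and cross-coupling and sets out from 24. N-iodosuccinimide in THF at 0 °C should iodinate the only free aromatic carbon to give 1-{3-[(3-acetyl-2,4,6-trihydroxy-5-iodophenyl)methyl]-2,6-dihydroxy-4-methoxy-5-methylphenyl}ethan-1-one F6. Stille coupling with tributyl(3-methylbut-2-en-1-yl)stannane and Pd(PPh3)4 (zerovalent palladium) in DMF at 80 °C then returns to the route at 25.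

**Further compounds**

F1 | step 7 | methyl 2-methyl-3-oxo-5-[2,4,6-tris(benzyloxy)phenyl]pentanoate (racemic) | COC(=O)C(C)C(=O)CCc1c(OCc2ccccc2)cc(OCc2ccccc2)cc1OCc1ccccc1
F2 | step 7 | methyl 3-methoxy-2-methyl-5-[2,4,6-tris(benzyloxy)phenyl]pent-2-enoate (alkene isomers) | COC(=O)C(C)=C(OC)CCc1c(OCc2ccccc2)cc(OCc2ccccc2)cc1OCc1ccccc1
F3 | step 7 | 3-methoxy-2-methyl-5-[2,4,6-tris(benzyloxy)phenyl]pent-2-enoic acid (alkene isomers) | OC(=O)C(C)=C(OC)CCc1c(OCc2ccccc2)cc(OCc2ccccc2)cc1OCc1ccccc1
F4 | step 7 | 3-methoxy-2-methyl-5-[2,4,6-tris(benzyloxy)phenyl]pent-2-enoyl chloride (alkene isomers) | O=C(Cl)C(C)=C(OC)CCc1c(OCc2ccccc2)cc(OCc2ccccc2)cc1OCc1ccccc1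
F5 | step 9 | 1,1'-bis(iminium) dichloride of 24 (both acetyl C=O replaced by C=NH2+) | COc1c(C)c(O)c(C(C)=[NH2+])c(O)c1Cc1c(O)cc(O)c(C(C)=[NH2+])c1O.[Cl-].[Cl-]
F6 | step 10 | 1-{3-[(3-acetyl-2,4,6-trihydroxy-5-iodophenyl)methyl]-2,6-dihydroxy-4-methoxy-5-methylphenyl}ethan-1-one | COc1c(C)c(O)c(C(C)=O)c(O)c1Cc1c(O)c(I)c(O)c(C(C)=O)c1O
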